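**Plan** (1-benzoxepine locants: O1, C2–C5, C5a, C6–C9, C9a; ring A = cyclohexane, ring B = oxepine)
Retrosynthesis: cut C7–Br and CH2–Br (back to a diol), trace CH3 on C9a back to CO2Me, then cut ring A at C9–C9a and C6–C5a into 2-silyloxy diene 12 and ring-B enoate 9; cut 9 at its ester carbon (lactone 7), then ring B at C3=C4 (metathesis) and at the lactone C–O bond (alcohol 4 + pent-4-enoic acid).
Forward: ring B is made first by ring-closing metathesis, ring A is fused onto it in one Diels–Alder step, and the two bromides are put in last.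
Stereochemistry: C2 from a Sharpless epoxidation; C5a and C9a from the suprafacial cycloaddition on the face anti to the C2 side chain; C7 from convex-face hydride reduction, then SN2 bromination with inversion.
Enabling feature: rings A and B are cis-fused at C5a–C9a, O1 sits on C9a, and C7 (para to C9a, next to the C6 gem-dimethyl group) can be carried as a ketone; so C5a=C9a can lie inside ring B as an α-alkoxy enoate and C6–C9 can come as a 2-silyloxy diene.

Key step: step 9

Remark: the target is taken exactly as drawn, i.e. the cis-fused (2R,5aR,7S,9aS) isomer with H-5a and CH3-9a on the same face, and the CH2Br group on the face of ring B opposite to ring A.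

Step 1
Reactants: 1 3-methylbut-2-en-1-ol (prenol)
Product: 2 (S)-(3,3-dimethyloxiran-2-yl)methanol
Conditions: Ti(OiPr)4 (5 mol %), L-(+)-diethyl tartrate (6 mol %), tBuOOH, 4 Å molecular sieves, CH2Cl2, −20 °C
Reagents that add atoms: tert-butyl hydroperoxide CC(C)(C)OO
Why: Sharpless asymmetric epoxidation of a primary allylic alcohol; the L-tartrate–titanium complex should deliver oxygen to the alkene face that makes the oxirane CH carbon S, and this carbon becomes C2 of the target.

Step 2
Reactants: 2 (S)-(3,3-dimethyloxiran-2-yl)methanol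
Product: 3 (S)-tert-butyl[(3,3-dimethyloxiran-2-yl)methoxy]diphenylsilane
Conditions: tBuPh2SiCl, imidazole, DMF, 0 °C to rt
Reagents that add atoms: tert-butyl(chloro)diphenylsilane CC(C)(C)[Si](Cl)(c1ccccc1)c1ccccc1
Why: Standard silylation of a primary alcohol; the bulky silyl ether later serves as the face-shielding group and the epoxide is not opened by imidazole.

Step 3
Reactants: 3 (S)-tert-butyl[(3,3-dimethyloxiran-2-yl)methoxy]diphenylsilane
Product: 4 (R)-1-[(tert-butyldiphenylsilyl)oxy]-3-methylbut-3-en-2-ol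
Conditions: Et2AlCl, lithium 2,2,6,6-tetramethylpiperidide (gives Et2Al(NC9H18)), toluene, 0 °C; aq. potassium sodium tartrate
Reagents that add atoms: none
Why: Aluminium amide-mediated isomerisation of an epoxide to an allylic alcohol (syn β-elimination); the base removes a methyl proton and the tertiary C–O bond breaks, so the secondary C–O bond and its configuration are kept.

Step 4
Reactants: 4 (R)-1-[(tert-butyldiphenylsilyl)oxy]-3-methylbut-3-en-2-ol; 5 pent-4-enoic acid
Product: 6 (R)-1-[(tert-butyldiphenylsilyl)oxy]-3-methylbut-3-en-2-yl pent-4-enoate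
Conditions: DCC, DMAP (cat.), CH2Cl2, 0 °C to rt
Reagents that add atoms: none
Why: Steglich esterification (carbodiimide activation, DMAP acyl transfer) of a secondary allylic alcohol; the stereocentre is not touched.

Step 5
Reactants: 6 (R)-1-[(tert-butyldiphenylsilyl)oxy]-3-methylbut-3-en-2-yl pent-4-enoate
Product: 7 (R)-7-{[(tert-butyldiphenylsilyl)oxy]methyl}-6-methyl-4,7-dihydrooxepin-2(3H)-one
Conditions: second-generation Grubbs catalyst RuCl2(=CHPh)(PCy3)(H2IMes) (5 mol %), toluene (2 mM), 80 °C
Reagents that add atoms: none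
Why: Ring-closing olefin metathesis between the monosubstituted and the 1,1-disubstituted alkene should close the seven-membered ring B at high dilution and fix the Z trisubstituted alkene that becomes C3=C4.

Step 6
Reactants: 7 (R)-7-{[(tert-butyldiphenylsilyl)oxy]methyl}-6-methyl-4,7-dihydrooxepin-2(3H)-one
Product: 8 (R)-7-{[(tert-butyldiphenylsilyl)oxy]methyl}-6-methyl-4,7-dihydrooxepin-2-yl diphenyl phosphate
Conditions: KN(SiMe3)2, (PhO)2P(O)Cl, HMPA, THF, −78 °C
Reagents that add atoms: diphenyl chlorophosphate O=P(Cl)(Oc1ccccc1)Oc1ccccc1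
Why: O-phosphorylation of the potassium lactone enolate gives the cyclic ketene acetal phosphate, a known entry to 2-substituted cyclic enol ethers; the stereocentre is not enolisable.

Step 7
Reactants: 8 (R)-7-{[(tert-butyldiphenylsilyl)oxy]methyl}-6-methyl-4,7-dihydrooxepin-2-yl diphenyl phosphate
Product: 9 methyl (R)-7-{[(tert-butyldiphenylsilyl)oxy]methyl}-6-methyl-4,7-dihydrooxepine-2-carboxylate
Conditions: Pd(PPh3)4 (10 mol %), CO (1 atm), MeOH, Et3N, DMF, 40 °C
Reagents that add atoms: carbon monoxide [C-]#[O+]; methanol CO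
Why: Palladium-catalysed alkoxycarbonylation (oxidative addition of zerovalent palladium into the enol phosphate C–O bond, CO insertion, methanolysis) installs the ester that turns the ring-B enol ether into a captodative dienophile.

Step 8
Reactants: 10 4-methylpent-1-en-3-ol (racemic)
Product: 12 tert-butyldimethyl[(4-methylpenta-1,3-dien-3-yl)oxy]silane, via 4-methylpent-1-en-3-one 11 (not isolated)
Conditions: Dess–Martin periodinane, CH2Cl2, 0 °C to rt; aq. NaHCO3/Na2S2O3 wash, dry; then Et3N, tBuMe2SiOTf, 0 °C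
Reagents that add atoms: tert-butyldimethylsilyl trifluoromethanesulfonate CC(C)(C)[Si](C)(C)OS(=O)(=O)C(F)(F)F
Why: Dess–Martin oxidation of the allylic alcohol, then soft enolisation and O-silylation at the only enolisable position (the isopropyl CH), should give the cross-conjugated 2-silyloxy diene; the volatile enone is used in solution.

Step 9
Reactants: 9 methyl (R)-7-{[(tert-butyldiphenylsilyl)oxy]methyl}-6-methyl-4,7-dihydrooxepine-2-carboxylate; 12 tert-butyldimethyl[(4-methylpenta-1,3-dien-3-yl)oxy]silane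
Product: 14 methyl (2R,5aR,9aS)-2-{[(tert-butyldiphenylsilyl)oxy]methyl}-3,6,6-trimethyl-7-oxo-5,5a,6,7,8,9-hexahydro-1-benzoxepine-9a(2H)-carboxylate, via silyl enol ether cycloadduct 13 (not isolated)
Conditions: 12 (3 equiv), BHT (cat.), CH2Cl2, 13 kbar, 40 °C; then 1 M HCl, THF, 0 °C
Reagents that add atoms: none
Why: Normal-electron-demand Diels–Alder reaction, concerted but asynchronous: the HOMO of diene 12 (largest coefficient at the CMe2 terminus, the enol ether carbon) meets the LUMO of the α-alkoxy enoate 9 (largest coefficient at the β carbon), so the C6–C5a bond leads and the C9–C9a bond follows, and mild acid then turns silyl enol ether 13 into ketone 14. The closest known reaction type is the [4+2] cycloaddition of 2-silyloxy dienes with α-oxygenated acrylates and cyclic enoates, where high pressure is the usual answer to a trisubstituted dienophile and a disubstituted diene terminus. Ring A is closed by an intermolecular suprafacial [4πs+2πs] cycloaddition onto the endocyclic double bond of ring B, so both new bonds enter the same face and the ring fusion can only be cis. C5a and C9a are thus set relative to each other by the Z geometry of the ring-B alkene, and relative to C2 by the CH2OSi group, which A(1,2) strain with the neighbouring vinylic methyl should hold pseudo-axial over one face of O1–C9a, so that the diene adds anti to it. The step needs regioselectivity (secured by the polarisation of both partners and because the other orientation would join the CMe2 terminus to the fully substituted C9a), site selectivity (the unactivated trisubstituted alkene of ring B is no dienophile) and facial selectivity (the C2 side chain). Pressure at 40 °C is chosen over heat because the Z-methyl of the diene would undergo a 1,5-hydrogen shift at the temperature a thermal reaction would need.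

Step 10
Reactants: 14 methyl (2R,5aR,9aS)-2-{[(tert-butyldiphenylsilyl)oxy]methyl}-3,6,6-trimethyl-7-oxo-5,5a,6,7,8,9-hexahydro-1-benzoxepine-9a(2H)-carboxylate
Product: 15 (2R,5aR,7R,9aS)-2-{[(tert-butyldiphenylsilyl)oxy]methyl}-9a-(hydroxymethyl)-3,6,6-trimethyl-2,5,5a,6,7,8,9,9a-octahydro-1-benzoxepin-7-ol
Conditions: LiAlH4, THF, 0 °C to rt
Reagents that add atoms: none
Why: LiAlH4 reduction of ester and ketone; hydride should reach C7 from the convex face anti to ring B (axial attack past axial hydrogens only, the other face being screened by the axial C6 methyl and by ring B), which places the new hydroxyl cis to O1 (7R).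

Step 11
Reactants: 15 (2R,5aR,7R,9aS)-2-{[(tert-butyldiphenylsilyl)oxy]methyl}-9a-(hydroxymethyl)-3,6,6-trimethyl-2,5,5a,6,7,8,9,9a-octahydro-1-benzoxepin-7-ol
Product: 16 [(2R,5aR,7R,9aS)-2-{[(tert-butyldiphenylsilyl)oxy]methyl}-7-hydroxy-3,6,6-trimethyl-5,5a,6,7,8,9-hexahydro-1-benzoxepin-9a(2H)-yl]methyl 4-methylbenzenesulfonate
Conditions: TsCl, Et3N, DMAP (cat.), CH2Cl2, 0 °C
Reagents that add atoms: 4-methylbenzenesulfonyl chloride Cc1ccc(cc1)S(=O)(=O)Cl
Why: Selective sulfonylation of the primary alcohol; the secondary C7 hydroxyl is flanked by the C6 gem-dimethyl group and should not react at 0 °C.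

Step 12
Reactants: 16 [(2R,5aR,7R,9aS)-2-{[(tert-butyldiphenylsilyl)oxy]methyl}-7-hydroxy-3,6,6-trimethyl-5,5a,6,7,8,9-hexahydro-1-benzoxepin-9a(2H)-yl]methyl 4-methylbenzenesulfonate
Product: 17 (2R,5aR,7R,9aS)-2-{[(tert-butyldiphenylsilyl)oxy]methyl}-3,6,6,9a-tetramethyl-2,5,5a,6,7,8,9,9a-octahydro-1-benzoxepin-7-ol
Conditions: LiEt3BH (4 equiv), THF, 0 °C to reflux
Reagents that add atoms: none
Why: SN2 hydride displacement of a primary tosylate by LiEt3BH, the usual way to turn a neopentyl-type CH2OH into CH3, converts the former activating group into the C9a methyl without touching a stereocentre.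

Step 13
Reactants: 17 (2R,5aR,7R,9aS)-2-{[(tert-butyldiphenylsilyl)oxy]methyl}-3,6,6,9a-tetramethyl-2,5,5a,6,7,8,9,9a-octahydro-1-benzoxepin-7-ol
Product: 18 (2R,5aR,7R,9aS)-2-(hydroxymethyl)-3,6,6,9a-tetramethyl-2,5,5a,6,7,8,9,9a-octahydro-1-benzoxepin-7-ol
Conditions: Bu4NF, THF, rt
Reagents that add atoms: none
Why: Fluoride-mediated cleavage of the silyl ether frees the primary alcohol.

Step 14
Reactants: 18 (2R,5aR,7R,9aS)-2-(hydroxymethyl)-3,6,6,9a-tetramethyl-2,5,5a,6,7,8,9,9a-octahydro-1-benzoxepin-7-ol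
Product: 19 (2R,5aR,7S,9aS)-7-bromo-2-(bromomethyl)-3,6,6,9a-tetramethyl-2,5,5a,6,7,8,9,9a-octahydro-1-benzoxepine
Conditions: CBr4 (5 equiv), P(n-C8H17)3 (5 equiv), toluene, 70 °C
Reagents that add atoms: carbon tetrabromide BrC(Br)(Br)Br
Why: Appel reaction with a small, nucleophilic trialkylphosphine; both hydroxyls become alkoxyphosphonium ions and are displaced by bromide, the primary one without stereochemical consequence and the hindered C7 one by SN2 from the convex face with inversion (7R to 7S).

**Compound list**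
1 | 3-methylbut-2-en-1-ol | CC(C)=CCO | starting material
2 | (S)-(3,3-dimethyloxiran-2-yl)methanol | CC1(C)O[C@H]1CO | intermediate
3 | (S)-tert-butyl[(3,3-dimethyloxiran-2-yl)methoxy]diphenylsilane | CC1(C)O[C@H]1CO[Si](c1ccccc1)(c1ccccc1)C(C)(C)C | intermediate
4 | (R)-1-[(tert-butyldiphenylsilyl)oxy]-3-methylbut-3-en-2-ol | C=C(C)[C@@H](O)CO[Si](c1ccccc1)(c1ccccc1)C(C)(C)C | intermediate
5 | pent-4-enoic acid | C=CCCC(=O)O | starting material
6 | (R)-1-[(tert-butyldiphenylsilyl)oxy]-3-methylbut-3-en-2-yl pent-4-enoate | C=CCCC(=O)O[C@H](C(C)=C)CO[Si](c1ccccc1)(c1ccccc1)C(C)(C)C | intermediate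
7 | (R)-7-{[(tert-butyldiphenylsilyl)oxy]methyl}-6-methyl-4,7-dihydrooxepin-2(3H)-one | CC1=CCCC(=O)O[C@H]1CO[Si](c1ccccc1)(c1ccccc1)C(C)(C)C | intermediate
8 | (R)-7-{[(tert-butyldiphenylsilyl)oxy]methyl}-6-methyl-4,7-dihydrooxepin-2-yl diphenyl phosphate | CC1=CCC=C(OP(=O)(Oc2ccccc2)Oc2ccccc2)O[C@H]1CO[Si](c1ccccc1)(c1ccccc1)C(C)(C)C | intermediate
9 | methyl (R)-7-{[(tert-butyldiphenylsilyl)oxy]methyl}-6-methyl-4,7-dihydrooxepine-2-carboxylate | CC1=CCC=C(C(=O)OC)O[C@H]1CO[Si](c1ccccc1)(c1ccccc1)C(C)(C)C | intermediate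
10 | 4-methylpent-1-en-3-ol (racemic) | CC(C)C(O)C=C | starting material
11 | 4-methylpent-1-en-3-one | CC(C)C(=O)C=C | intermediate
12 | tert-butyldimethyl[(4-methylpenta-1,3-dien-3-yl)oxy]silane | CC(C)=C(O[Si](C)(C)C(C)(C)C)C=C | intermediate
13 | methyl (2R,5aR,9aS)-7-[(tert-butyldimethylsilyl)oxy]-2-{[(tert-butyldiphenylsilyl)oxy]methyl}-3,6,6-trimethyl-5,5a,6,9-tetrahydro-1-benzoxepine-9a(2H)-carboxylate (cis-fused) | CC1=CC[C@@H]2C(C)(C)C(O[Si](C)(C)C(C)(C)C)=CC[C@]2(C(=O)OC)O[C@H]1CO[Si](c1ccccc1)(c1ccccc1)C(C)(C)C | intermediate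
14 | methyl (2R,5aR,9aS)-2-{[(tert-butyldiphenylsilyl)oxy]methyl}-3,6,6-trimethyl-7-oxo-5,5a,6,7,8,9-hexahydro-1-benzoxepine-9a(2H)-carboxylate (cis-fused) | CC1=CC[C@@H]2C(C)(C)C(=O)CC[C@]2(C(=O)OC)O[C@H]1CO[Si](c1ccccc1)(c1ccccc1)C(C)(C)C | intermediate
15 | (2R,5aR,7R,9aS)-2-{[(tert-butyldiphenylsilyl)oxy]methyl}-9a-(hydroxymethyl)-3,6,6-trimethyl-2,5,5a,6,7,8,9,9a-octahydro-1-benzoxepin-7-ol | CC1=CC[C@@H]2C(C)(C)[C@H](O)CC[C@]2(CO)O[C@H]1CO[Si](c1ccccc1)(c1ccccc1)C(C)(C)C | intermediate
16 | [(2R,5aR,7R,9aS)-2-{[(tert-butyldiphenylsilyl)oxy]methyl}-7-hydroxy-3,6,6-trimethyl-5,5a,6,7,8,9-hexahydro-1-benzoxepin-9a(2H)-yl]methyl 4-methylbenzenesulfonate | CC1=CC[C@@H]2C(C)(C)[C@H](O)CC[C@]2(COS(=O)(=O)c3ccc(C)cc3)O[C@H]1CO[Si](c1ccccc1)(c1ccccc1)C(C)(C)C | intermediate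
17 | (2R,5aR,7R,9aS)-2-{[(tert-butyldiphenylsilyl)oxy]methyl}-3,6,6,9a-tetramethyl-2,5,5a,6,7,8,9,9a-octahydro-1-benzoxepin-7-ol | CC1=CC[C@@H]2C(C)(C)[C@H](O)CC[C@]2(C)O[C@H]1CO[Si](c1ccccc1)(c1ccccc1)C(C)(C)C | intermediate
18 | (2R,5aR,7R,9aS)-2-(hydroxymethyl)-3,6,6,9a-tetramethyl-2,5,5a,6,7,8,9,9a-octahydro-1-benzoxepin-7-ol | CC1=CC[C@@H]2C(C)(C)[C@H](O)CC[C@]2(C)O[C@H]1CO | intermediate
19 | (2R,5aR,7S,9aS)-7-bromo-2-(bromomethyl)-3,6,6,9a-tetramethyl-2,5,5a,6,7,8,9,9a-octahydro-1-benzoxepine | CC1=CC[C@@H]2C(C)(C)[C@@H](Br)CC[C@]2(C)O[C@H]1CBr | target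

**Step count and risks**
Total step count: 14. Longest linear sequence: 13 steps (steps 1–7 and 9–14); step 8 is a one-step side branch.

Steps most likely to fail:

1. Step 9. The trisubstituted, donor-substituted dienophile may react too slowly with the fully substituted diene terminus, so that isomerisation or oligomerisation of 12 wins, and the C2 side chain may discriminate the two faces only partly. The fallback is a stepwise ionic annulation in place of the cycloaddition and sets out from 9 and 12. TiCl4 in CH2Cl2 at −78 °C should chelate O1 and the ester carbonyl of 9 and bring about a Mukaiyama–Michael addition of the CMe2 terminus of 12 to the β carbon, giving after aqueous work-up methyl (3R,7R)-7-{[(tert-butyldiphenylsilyl)oxy]methyl}-6-methyl-3-(2-methyl-3-oxopent-4-en-2-yl)-2,3,4,7-tetrahydrooxepine-2-carboxylate F1 as a mixture at the ester-bearing carbon. KOtBu (0.2 equiv) in THF/tBuOH at 0 °C should then close ring A by an intramolecular 6-endo-trig Michael addition of the ester enolate to the vinyl ketone, and the sequence comes back to the route at 14.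

2. Step 14. The alkoxyphosphonium ion at the neopentyl-type C7 may ionise with a 1,2-shift of the antiperiplanar ring bond or methyl group, or undergo E2 elimination towards C8, instead of SN2 displacement. The fallback separates the two substitutions and takes the hindered one through a sulfonate; it sets out from 18. CBr4/PPh3 in CH2Cl2 at 0 °C should brominate only the primary alcohol to give (2R,5aR,7R,9aS)-2-(bromomethyl)-3,6,6,9a-tetramethyl-2,5,5a,6,7,8,9,9a-octahydro-1-benzoxepin-7-ol F2. ClCH2SO2Cl/pyridine should convert it into (2R,5aR,7R,9aS)-2-(bromomethyl)-3,6,6,9a-tetramethyl-2,5,5a,6,7,8,9,9a-octahydro-1-benzoxepin-7-yl chloromethanesulfonate F3. LiBr in DMF at 50 °C should then displace this leaving group with inversion under non-ionising conditions, and the sequence comes back to the route at 19.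

3. Step 12. SN2 at the neopentyl-type carbon may be too slow, so that hydride attacks sulfur and returns diol 15, or O1 participates and the skeleton rearranges. The fallback is a radical deoxygenation with no substitution at carbon and sets out from 15. 1,1'-Thiocarbonyldiimidazole/DMAP in CH2Cl2 should acylate only the primary hydroxyl to give O-{[(2R,5aR,7R,9aS)-2-{[(tert-butyldiphenylsilyl)oxy]methyl}-7-hydroxy-3,6,6-trimethyl-5,5a,6,7,8,9-hexahydro-1-benzoxepin-9a(2H)-yl]methyl} 1H-imidazole-1-carbothioate F4. Bu3SnH (kept concentrated to outrun 5-exo cyclisation of the primary radical onto C4) and AIBN in toluene at 110 °C (Barton–McCombie deoxygenation) should then give the methyl group, and the sequence comes back to the route at 17.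

**Further compounds**
F1 | step 9 | methyl (3R,7R)-7-{[(tert-butyldiphenylsilyl)oxy]methyl}-6-methyl-3-(2-methyl-3-oxopent-4-en-2-yl)-2,3,4,7-tetrahydrooxepine-2-carboxylate (both C2 epimers) | CC1=CC[C@H](C(C)(C)C(=O)C=C)C(C(=O)OC)O[C@H]1CO[Si](c1ccccc1)(c1ccccc1)C(C)(C)C
F2 | step 14 | (2R,5aR,7R,9aS)-2-(bromomethyl)-3,6,6,9a-tetramethyl-2,5,5a,6,7,8,9,9a-octahydro-1-benzoxepin-7-ol | CC1=CC[C@@H]2C(C)(C)[C@H](O)CC[C@]2(C)O[C@H]1CBr
F3 | step 14 | (2R,5aR,7R,9aS)-2-(bromomethyl)-3,6,6,9a-tetramethyl-2,5,5a,6,7,8,9,9a-octahydro-1-benzoxepin-7-yl chloromethanesulfonate | CC1=CC[C@@H]2C(C)(C)[C@H](OS(=O)(=O)CCl)CC[C@]2(C)O[C@H]1CBr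
F4 | step 12 | O-{[(2R,5aR,7R,9aS)-2-{[(tert-butyldiphenylsilyl)oxy]methyl}-7-hydroxy-3,6,6-trimethyl-5,5a,6,7,8,9-hexahydro-1-benzoxepin-9a(2H)-yl]methyl} 1H-imidazole-1-carbothioate | CC1=CC[C@@H]2C(C)(C)[C@H](O)CC[C@]2(COC(=S)n3ccnc3)O[C@H]1CO[Si](c1ccccc1)(c1ccccc1)C(C)(C)C
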